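## Structural features

The target 23 is a flavonol: a benzo ring A (C4a to C8a), a 4-pyranone ring C (O1, C2, C3, C4) and an unsubstituted phenyl ring B on C2, with hydroxyls on C3, C5 and C7. C8 carries the only stereocentre, a benzylic methine of R configuration (priorities: flavonol aryl > CH2C=O > CH2CH2Ar > H). Its two arms are a 2-(4-hydroxy-3-methoxyphenyl)ethyl group and a 2-oxo-4-phenylbutyl group, so the side chain is a 1,7-diarylheptan-3-one joined to ring A through its C5. No second stereocentre is adjacent, so the task is absolute control at a carbon that has no heteroatom handle. Ring A is a phloroglucinol with five of six positions substituted; only C6 keeps a hydrogen, and the chain sits between O7 and O1. Fragile features are the four free hydroxyls (oxidation-prone in base), the chain ketone lying gamma to a ring carbon with an ortho oxygen (hemiketal or 4H-chromene closure under acid), and the electron-rich benzylic C–H (retro-Michael cleavage through a quinone methide would erase the centre). The real difficulty is regiochemical: the three ring-A oxygens must be told apart so that the pyranone closes through the oxygen flanked by C8 and C4a, and not through the C5 oxygen, which would give the 6-alkyl isomer. The key step uses exactly this feature: O1 is the only acylable oxygen and carries a benzoate that becomes C2 plus ring B, while C3 is the acidic methylene of the aryl benzyloxymethyl ketone on C4a.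

## Logic of the disconnections

23 to 22. The four O–benzyl bonds (O3, O5, O7 and the guaiacyl oxygen) are cut together. One neutral hydrogenolysis then frees every hydroxyl in the last flask, so the sensitive polyphenol and the hemiketal-prone hydroxy ketone never meet acid or base. No skeletal simplification results, only protection. The forward step must spare the C2=C3 bond and the chain ketone.

22 to 20 (through 21). O1–C2 and C2–C3 are cut, which opens ring C and returns the benzoyl group to O1. The reason is that an ester on O1 stores the regiochemistry of closure and supplies C2 with ring B in a single group. The gain is one ring and one C–C bond, with the 3-oxygen already at its final oxidation level. The forward step needs an enolate at one site only and an acid stage that also frees the chain ketone.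

20 to 18 and 19. The ester C–O bond on O1 is cut. In 18 the only free hydroxyl is the one between the chain and the acyl group, so no selectivity question arises. The demand is acylation of a hindered, hydrogen-bonded phenol without enolising the neighbouring ketone.

18 to 15 and 16 (through 17). The bond between the carbonyl carbon and the benzyloxymethyl carbon is cut and the carbonyl is taken back to the aldehyde level. A Fries-type transfer needs a Lewis acid, which would threaten the dioxolane and the benzyl ethers peri and alpha to the new carbonyl. Two non-acidic operations avoid this. The demand is 1,2-addition next to a phenoxide and oxidation of a doubly ortho-substituted carbinol.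

15 to 12 and 13. The aryl–CHO bond (future C4a–C4) is cut. Compound 12 has two ring hydrogens, and only magnesium templating through the free hydroxyl distinguishes the ortho one from the one between the two benzyloxy groups. The gain is a regiospecific one-carbon introduction. The demand is that the dioxolane survives the magnesium salt and the work-up.

12 to 11. The two dioxolane C–O bonds are cut. The chain carbonyl must be non-enolisable in the key step and must come off in the same acid stage. The demand is that ketal formation outcompetes capture of the carbonyl by the neighbouring phenol.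

11 to 8 and 9 (through 10). The bond between the chain carbonyl and the phenethyl CH2 is cut and the aryl ester C–O bond is re-formed. The lactone serves twice: it masks O1 selectively and it is the acyl donor for the ketone. The gain is eight carbons added and the only free phenol released at exactly the right oxygen. The demand is mono-addition, secured by the N-methoxy-N-methylamide 10.

8 to 7. The C4–H bond at the stereocentre is cut, which returns the C3=C4 double bond. The planar coumarin is then the substrate for catalyst-controlled hydride delivery. The demand is high facial selectivity on a beta-carbon crowded by the peri benzyloxy group.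

7 to 6. Three O–benzyl bonds are cut. Benzylation after ring formation means the acid-promoted condensation runs on free phenols and one operation protects all three.

6 to 4 and 5. The aryl–C4 bond and the lactone O–C2 bond are cut. Because 5 is threefold symmetric, only one coumarin can form, and ring formation itself differentiates one oxygen from the other two. The demand is a mild acid so that the guaiacol ring of 4 stays out of the reaction.

4 to 1 and 2 (through 3). The bond between the ketone carbon and the ester-bearing CH2 is cut. Both pieces are commercial, and the activated acid 3 accepts the malonate half-ester without phenol protection.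

A check of 20 and 22 against 23 shows the same R centre and the same substitution pattern; nothing in these structures needs correction.

## Other disconnections considered

Alternative 1: Ring A is cut at C8–C8a and C6–C7 (C4a–C8a then forms in the closing electrocyclisation). The fragments are the chiral siloxyalkyne A1 and 3-ethoxycyclobut-2-en-1-one A2. In the forward direction heating would open A2 to a vinylketene, which would add [2+2] to A1. The resulting vinylcyclobutenone would open (4π) and reclose (6π) to phenol A3.
- In its favour: A3 would emerge with three differentiated oxygens and the free hydroxyl next to the chain, which is exactly O1. On this point it equals the lactone device of the chosen plan. The stereocentre could be set on an acyclic acid by auxiliary chemistry before ring A exists, which avoids asymmetric reduction of a crowded coumarin; that is arguably better.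
- Against it here: A1 needs a multistep preparation (chiral acid, ynolate homologation, silylation). A3 still lacks C4 and ring C, so the ortho-acylation problem and the same Baker–Venkataraman closure remain. O5 would end as an ethyl ether that hydrogenolysis cannot remove, and its Lewis-acid cleavage would sit next to a guaiacyl methyl ether.
- Comparison: the pericyclic cascade is mechanistically elegant and regiochemically self-contained, whereas the chosen plan is ionic and relies on symmetry plus templating. In step count Alternative 1 replaces the five-step front end with a longer one and adds deprotection steps.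

Alternative 2: Ring C is cut at C4a–C4, C4–C3 and O1–C2. The components are the iodoresorcinol A4, phenylacetylene A5 and carbon monoxide A6. In the forward direction a palladium catalyst would insert into the C–I bond, take up A6 and couple with A5 to an ortho-hydroxyaryl ynone. This would close 6-endo through O1 to flavone A7.
- In its favour: three bonds and one ring would form in one convergent operation. The precursor of A4 is a symmetric 2-alkyl-5-benzyloxyresorcinol, so iodination has no regiochemical choice; on this point it is better than the chosen plan, which depends on magnesium templating. Closure through O1 is automatic because the other hydroxyl is para to the ynone, which equals the chosen plan.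
- Against it here: A7 has no oxygen on C3. A late oxidation of the finished flavone (after protecting the 7-hydroxyl) would be required, whereas the chosen plan brings that oxygen in with the ketone. Oxidative addition into an iodide flanked by two oxygen substituents on a very electron-rich ring is expected to be slow, direct alkynylation without insertion of A6 competes, and 5-exo closure to an aurone is the known alternative. The lactone route also does not lead to the symmetric resorcinol, so a new front end would be needed.
- Comparison: the organometallic cycle is shorter on paper up to A7. Once the C3 oxidation and protecting-group work are counted, the step economy is at best equal.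

Alternative 3: Ring A is cut at C4a–C8a, which leads back to the acyclic triketo ester A8. In the forward direction a magnesium alkoxide would fold A8 so that the C6 carbanion attacks the ester carbonyl (Claisen mode). Aromatisation would give the acetophenone A9.
- In its favour: ring A and its acyl group would arise together. The 1,3-relation of chain and acyl is fixed by chain connectivity, with no aromatic substitution at all; this is equal to or better than the formylation of the chosen plan.
- Against it here: A8 is a sensitive polyketone whose ester is flanked by a bulky branched substituent, which slows the Claisen mode relative to the competing aldol folding to a resorcylate. A9 has two hydroxyls ortho to the acetyl group, so the choice between O1 and O5 returns and must be solved by selective benzylation. The acetyl group has no omega-oxygen, so the 3-hydroxyl again needs a late oxidation, and the oxidative chalcone route is prone to aurone formation with a 6'-oxygen present.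
- Comparison: the biomimetic folding is strong on bond count for ring A. The chosen plan gets the oxygen differentiation from the lactone without extra steps and has the better overall step economy.

Key step: step 11

Assumption on the chemistry: the (S)-configured bisphosphine is taken to deliver hydride to the face of C4 that gives (4R)-8; if a test reduction showed the opposite sense, the (R)-ligand would be used and nothing else would change.

Naming remark: "ketal chain" stands for the (2R)-4-[4-(benzyloxy)-3-methoxyphenyl]-1-[2-(2-phenylethyl)-1,3-dioxolan-2-yl]butan-2-yl group.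

## Route

Step 1
Reactants: 1 dihydroferulic acid, 3-(4-hydroxy-3-methoxyphenyl)propanoic acid; 2 potassium ethyl malonate
Product: 4 ethyl 5-(4-hydroxy-3-methoxyphenyl)-3-oxopentanoate, via acyl imidazolide 3 (not isolated)
Conditions: CDI (1.1 equiv), THF, rt; then 2, MgCl2, Et3N, MeCN, rt → 45 °C; 1 M aq. HCl
Reagents that add atoms: 1,1'-carbonyldiimidazole, O=C(n1ccnc1)n1ccnc1 (its imidazole is carried only by intermediate 3)
Why: Masamune–Brooks homologation: the carboxylic acid is activated chemoselectively over the phenol, and the magnesium malonate half-ester C-acylates and decarboxylates on acidification to the beta-keto ester.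

Step 2
Reactants: 4 ethyl 5-(4-hydroxy-3-methoxyphenyl)-3-oxopentanoate; 5 phloroglucinol, benzene-1,3,5-triol
Product: 6 5,7-dihydroxy-4-[2-(4-hydroxy-3-methoxyphenyl)ethyl]-2H-chromen-2-one
Conditions: CF3CO2H, rt → 50 °C
Reagents that add atoms: none
Why: Pechmann condensation; the threefold symmetry of 5 allows only one coumarin, and ring formation marks the lactone oxygen as the future O1. Phloroglucinol is far more nucleophilic than the guaiacol ring, so a mild acid suffices.

Step 3
Reactants: 6 5,7-dihydroxy-4-[2-(4-hydroxy-3-methoxyphenyl)ethyl]-2H-chromen-2-one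
Product: 7 5,7-bis(benzyloxy)-4-{2-[4-(benzyloxy)-3-methoxyphenyl]ethyl}-2H-chromen-2-one
Conditions: BnBr (3.6 equiv), K2CO3, DMF, 60 °C
Reagents that add atoms: benzyl bromide, BrCc1ccccc1
Why: Williamson etherification of all three phenols in one operation; the lactone is stable to carbonate in an aprotic solvent, and the pyranone deactivates the ring toward C-benzylation.

Step 4
Reactants: 7 5,7-bis(benzyloxy)-4-{2-[4-(benzyloxy)-3-methoxyphenyl]ethyl}-2H-chromen-2-one
Product: 8 (4R)-5,7-bis(benzyloxy)-4-{2-[4-(benzyloxy)-3-methoxyphenyl]ethyl}-3,4-dihydro-2H-chromen-2-one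
Conditions: Cu(OAc)2·H2O (3 mol %), (S)-DTBM-SEGPHOS (3 mol %), (EtO)2MeSiH, t-BuOH, toluene, 0 °C → rt
Reagents that add atoms: none
Why: Asymmetric conjugate reduction of a beta,beta-disubstituted unsaturated lactone by a ligand-bound copper hydride, a reaction established for 4-substituted coumarins. The chiral bisphosphine selects the face of C4 by distinguishing the fused aryl ring from the arylethyl chain, and t-BuOH protonates the copper enolate at C3. C4–H is not acidic afterwards, so the centre is configurationally stable.

Step 5
Reactants: 8 (4R)-5,7-bis(benzyloxy)-4-{2-[4-(benzyloxy)-3-methoxyphenyl]ethyl}-3,4-dihydro-2H-chromen-2-one; 9 2-phenylethylmagnesium chloride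
Product: 11 (5R)-5-[2,4-bis(benzyloxy)-6-hydroxyphenyl]-7-[4-(benzyloxy)-3-methoxyphenyl]-1-phenylheptan-3-one, via Weinreb amide 10 (not isolated)
Conditions: MeNH(OMe)·HCl (1.6 equiv), i-PrMgCl (3.2 equiv), THF, −20 °C, then 8; then 9 (2.5 equiv), −20 → 0 °C; aq. NH4Cl
Reagents that add atoms: N,O-dimethylhydroxylamine hydrochloride, CNOC.Cl (its atoms are carried only by intermediate 10)
Why: Weinreb ketone synthesis run in one flask: the magnesium amide opens the aryl lactone, and the chelated tetrahedral adduct of the Grignard reagent prevents double addition. Not isolating 10 avoids relactonisation of the hydroxy amide; the stereocentre is beta to the carbonyl and is not touched.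

Step 6
Reactants: 11 (5R)-5-[2,4-bis(benzyloxy)-6-hydroxyphenyl]-7-[4-(benzyloxy)-3-methoxyphenyl]-1-phenylheptan-3-one
Product: 12 3,5-bis(benzyloxy)-2-[ketal chain]phenol
Conditions: HOCH2CH2OH (10 equiv), PPTS (cat.), toluene, reflux, Dean–Stark
Reagents that add atoms: ethylene glycol, OCCO
Why: Acid-catalysed ketalisation under water removal. A cyclic aryl alkyl ketal or 4H-chromene formed by the neighbouring phenol re-ionises easily because phenol is the better leaving group, so the equilibrating mixture should drain into the dialkyl dioxolane.

Step 7
Reactants: 12 3,5-bis(benzyloxy)-2-[ketal chain]phenol; 13 paraformaldehyde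
Product: 15 4,6-bis(benzyloxy)-2-hydroxy-3-[ketal chain]benzaldehyde, via hydroxymethyl phenol 14 (not isolated)
Conditions: MgCl2 (2 equiv), Et3N (4 equiv), 13 (7 equiv), MeCN, reflux; sat. aq. NH4Cl
Reagents that add atoms: none
Why: Casnati–Skattebøl ortho-formylation: the magnesium phenoxide delivers formaldehyde to the only free ortho position through a six-membered chelate, and a second formaldehyde oxidises the hydroxymethyl group by hydride transfer. The ring hydrogen between the two benzyloxy groups has no such delivery path, and the mildly basic medium and buffered work-up spare the dioxolane.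

Step 8
Reactants: 15 4,6-bis(benzyloxy)-2-hydroxy-3-[ketal chain]benzaldehyde; 16 tributyl[(benzyloxy)methyl]stannane
Product: 17 2-(benzyloxy)-1-{4,6-bis(benzyloxy)-2-hydroxy-3-[ketal chain]phenyl}ethan-1-ol (both carbinol epimers)
Conditions: 16 (2.6 equiv), n-BuLi (2.5 equiv), THF, −78 °C; then 15, −78 → −40 °C; sat. aq. NH4Cl
Reagents that add atoms: none
Why: Tin–lithium exchange gives (benzyloxymethyl)lithium; one equivalent deprotonates the phenol and a second adds 1,2 to the aldehyde. The new carbinol centre is uncontrolled and is removed in the next step; the crude diol is carried on without acid contact.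

Step 9
Reactants: 17 2-(benzyloxy)-1-{4,6-bis(benzyloxy)-2-hydroxy-3-[ketal chain]phenyl}ethan-1-ol
Product: 18 2-(benzyloxy)-1-{4,6-bis(benzyloxy)-2-hydroxy-3-[ketal chain]phenyl}ethan-1-one
Conditions: activated MnO2 (20 equiv), CH2Cl2, rt
Reagents that add atoms: none
Why: Heterogeneous MnO2 oxidation of a benzylic carbinol, which tolerates the free phenol, benzyl ethers and the dioxolane. The product is stabilised by the hydrogen bond between O1–H and the new carbonyl.

Step 10
Reactants: 18 2-(benzyloxy)-1-{4,6-bis(benzyloxy)-2-hydroxy-3-[ketal chain]phenyl}ethan-1-one; 19 benzoyl chloride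
Product: 20 3,5-bis(benzyloxy)-2-[(benzyloxy)acetyl]-6-[ketal chain]phenyl benzoate
Conditions: 19 (1.5 equiv), Et3N, DMAP (cat.), CH2Cl2, 0 °C → rt
Reagents that add atoms: none
Why: DMAP-catalysed O-acylation; the N-benzoylpyridinium ion is reactive enough for the hindered, hydrogen-bonded phenol, and the amine base is too weak to start the acyl transfer early. Only one hydroxyl is present, so the benzoate must sit on O1.

Step 11
Reactants: 20 3,5-bis(benzyloxy)-2-[(benzyloxy)acetyl]-6-[ketal chain]phenyl benzoate
Product: 22 3,5,7-tris(benzyloxy)-8-[(3R)-1-[4-(benzyloxy)-3-methoxyphenyl]-5-oxo-7-phenylheptan-3-yl]-2-phenyl-4H-chromen-4-one, via diketone 21 (not isolated)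
Conditions: LiN(SiMe3)2 (2.5 equiv), THF, −78 → 0 °C; then 3 M aq. HCl, THF, 50 °C
Reagents that add atoms: water, O
Why: Baker–Venkataraman rearrangement followed by acid cyclodehydration, the classical entry to 3-alkoxyflavones. The amide base removes a proton from the only enolisable position, the CH2 between the aryl carbonyl and the benzyloxy group; the chain carbonyl is locked as a dioxolane, which matters because its alpha-carbon could otherwise reach the benzoate through an equally favourable six-membered transition state. The enolate carbon attacks the benzoate carbonyl on O1 through a six-membered cyclic transition state, and collapse of the tetrahedral alkoxide expels the phenoxide and forms C2–C3, the stabilised diketonate of 21 driving the transfer. Aqueous HCl protonates 21, O1–H adds to the benzoyl carbonyl in a 6-exo-trig closure, and loss of water from the 2-hydroxychromanone gives the aromatic pyranone ring C (O1–C2); the same acid hydrolyses the dioxolane to the chain ketone. No stereocentre is created, and the existing one has no acidic hydrogen and is untouched by the base or by dilute acid at 50 °C. Closure through O1 is secured by the substrate, because O5 and O7 are benzyl ethers and cannot add. C-acylation over O-acylation of the enolate is enforced by ring size, six-membered for carbon against eight-membered for oxygen. The 3-oxygen arrives with the ketone at its final oxidation level, so the finished flavone needs no oxidation.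

Step 12
Reactants: 22 3,5,7-tris(benzyloxy)-8-[(3R)-1-[4-(benzyloxy)-3-methoxyphenyl]-5-oxo-7-phenylheptan-3-yl]-2-phenyl-4H-chromen-4-one
Product: 23 3,5,7-trihydroxy-8-[(3R)-1-(4-hydroxy-3-methoxyphenyl)-5-oxo-7-phenylheptan-3-yl]-2-phenyl-4H-chromen-4-one
Conditions: H2 (1 atm), Pd/C (10 wt %), EtOAc–MeOH, rt
Reagents that add atoms: none
Why: Catalytic hydrogenolysis of four aryl and enol benzyl ethers under neutral conditions; the dialkyl ketone, the aryl methyl ether and the pyranone double bond are normally retained at ambient pressure. The neutral medium avoids hemiketal formation and retro-Michael cleavage at the stereocentre.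

## Compound list

1 | dihydroferulic acid, 3-(4-hydroxy-3-methoxyphenyl)propanoic acid | COc1cc(CCC(=O)O)ccc1O | starting material
2 | potassium ethyl malonate, potassium 3-ethoxy-3-oxopropanoate | CCOC(=O)CC(=O)[O-].[K+] | starting material
3 | 1-[3-(4-hydroxy-3-methoxyphenyl)propanoyl]-1H-imidazole | COc1cc(CCC(=O)n2ccnc2)ccc1O | intermediate (not isolated)
4 | ethyl 5-(4-hydroxy-3-methoxyphenyl)-3-oxopentanoate | CCOC(=O)CC(=O)CCc1ccc(O)c(OC)c1 | intermediate
5 | phloroglucinol, benzene-1,3,5-triol | Oc1cc(O)cc(O)c1 | starting material
6 | 5,7-dihydroxy-4-[2-(4-hydroxy-3-methoxyphenyl)ethyl]-2H-chromen-2-one | COc1cc(CCc2cc(=O)oc3cc(O)cc(O)c23)ccc1O | intermediate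
7 | 5,7-bis(benzyloxy)-4-{2-[4-(benzyloxy)-3-methoxyphenyl]ethyl}-2H-chromen-2-one | COc1cc(CCc2cc(=O)oc3cc(OCc4ccccc4)cc(OCc4ccccc4)c23)ccc1OCc1ccccc1 | intermediate
8 | (4R)-5,7-bis(benzyloxy)-4-{2-[4-(benzyloxy)-3-methoxyphenyl]ethyl}-3,4-dihydro-2H-chromen-2-one | COc1cc(CC[C@@H]2CC(=O)Oc3cc(OCc4ccccc4)cc(OCc4ccccc4)c32)ccc1OCc1ccccc1 | intermediate
9 | 2-phenylethylmagnesium chloride | Cl[Mg]CCc1ccccc1 | starting material
10 | (3R)-3-[2,4-bis(benzyloxy)-6-hydroxyphenyl]-5-[4-(benzyloxy)-3-methoxyphenyl]-N-methoxy-N-methylpentanamide | COc1cc(CC[C@H](CC(=O)N(C)OC)c2c(O)cc(OCc3ccccc3)cc2OCc2ccccc2)ccc1OCc1ccccc1 | intermediate (not isolated)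
11 | (5R)-5-[2,4-bis(benzyloxy)-6-hydroxyphenyl]-7-[4-(benzyloxy)-3-methoxyphenyl]-1-phenylheptan-3-one | COc1cc(CC[C@H](CC(=O)CCc2ccccc2)c2c(O)cc(OCc3ccccc3)cc2OCc2ccccc2)ccc1OCc1ccccc1 | intermediate
12 | 3,5-bis(benzyloxy)-2-[(2R)-4-[4-(benzyloxy)-3-methoxyphenyl]-1-[2-(2-phenylethyl)-1,3-dioxolan-2-yl]butan-2-yl]phenol | COc1cc(CC[C@H](CC2(CCc3ccccc3)OCCO2)c2c(OCc3ccccc3)cc(OCc3ccccc3)cc2O)ccc1OCc1ccccc1 | intermediate
13 | paraformaldehyde (drawn as the monomer) | C=O | starting material
14 | 3,5-bis(benzyloxy)-2-(hydroxymethyl)-6-[ketal chain]phenol | COc1cc(CC[C@H](CC2(CCc3ccccc3)OCCO2)c2c(OCc3ccccc3)cc(OCc3ccccc3)c(CO)c2O)ccc1OCc1ccccc1 | intermediate (not isolated)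
15 | 4,6-bis(benzyloxy)-2-hydroxy-3-[ketal chain]benzaldehyde | COc1cc(CC[C@H](CC2(CCc3ccccc3)OCCO2)c2c(OCc3ccccc3)cc(OCc3ccccc3)c(C=O)c2O)ccc1OCc1ccccc1 | intermediate
16 | tributyl[(benzyloxy)methyl]stannane | CCCC[Sn](CCCC)(CCCC)COCc1ccccc1 | starting material
17 | 2-(benzyloxy)-1-{4,6-bis(benzyloxy)-2-hydroxy-3-[ketal chain]phenyl}ethan-1-ol (both carbinol epimers) | COc1cc(CC[C@H](CC2(CCc3ccccc3)OCCO2)c2c(OCc3ccccc3)cc(OCc3ccccc3)c(C(O)COCc3ccccc3)c2O)ccc1OCc1ccccc1 | intermediate
18 | 2-(benzyloxy)-1-{4,6-bis(benzyloxy)-2-hydroxy-3-[ketal chain]phenyl}ethan-1-one | COc1cc(CC[C@H](CC2(CCc3ccccc3)OCCO2)c2c(OCc3ccccc3)cc(OCc3ccccc3)c(C(=O)COCc3ccccc3)c2O)ccc1OCc1ccccc1 | intermediate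
19 | benzoyl chloride | O=C(Cl)c1ccccc1 | starting material
20 | 3,5-bis(benzyloxy)-2-[(benzyloxy)acetyl]-6-[ketal chain]phenyl benzoate | COc1cc(CC[C@H](CC2(CCc3ccccc3)OCCO2)c2c(OCc3ccccc3)cc(OCc3ccccc3)c(C(=O)COCc3ccccc3)c2OC(=O)c2ccccc2)ccc1OCc1ccccc1 | intermediate
21 | 2-(benzyloxy)-1-{4,6-bis(benzyloxy)-2-hydroxy-3-[ketal chain]phenyl}-3-phenylpropane-1,3-dione | COc1cc(CC[C@H](CC2(CCc3ccccc3)OCCO2)c2c(OCc3ccccc3)cc(OCc3ccccc3)c(C(=O)C(OCc3ccccc3)C(=O)c3ccccc3)c2O)ccc1OCc1ccccc1 | intermediate (not isolated)
22 | 3,5,7-tris(benzyloxy)-8-[(3R)-1-[4-(benzyloxy)-3-methoxyphenyl]-5-oxo-7-phenylheptan-3-yl]-2-phenyl-4H-chromen-4-one | COc1cc(CC[C@H](CC(=O)CCc2ccccc2)c2c(OCc3ccccc3)cc(OCc3ccccc3)c3c(=O)c(OCc4ccccc4)c(-c4ccccc4)oc23)ccc1OCc1ccccc1 | intermediate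
23 | 3,5,7-trihydroxy-8-[(3R)-1-(4-hydroxy-3-methoxyphenyl)-5-oxo-7-phenylheptan-3-yl]-2-phenyl-4H-chromen-4-one | COc1cc(CC[C@H](CC(=O)CCc2ccccc2)c2c(O)cc(O)c3c(=O)c(O)c(-c4ccccc4)oc23)ccc1O | target

## Step count and least certain steps

Total step count: 12. Longest linear sequence: 12 steps (1 to 23); every other component is commercial.

Step 11 (key step). The most likely failure is stalling of the acyl transfer, because the benzoate carbonyl lies between the branched C8 chain and the twisted acyl group and the attacking enolate is alpha-oxygenated; slow transfer leaves time for intermolecular cleavage of the benzoate. In the acid stage, partial loss of the peri 5-O-benzyl group is possible but harmless, since step 12 removes it anyway. Fallback: form the same C2–C3 bond intermolecularly and bypass 20. Starting from 18, the phenoxide–enolate dianion is generated with LiN(SiMe3)2 (3.2 equiv, THF, −78 °C) and treated with 19. Any O-benzoylated material is 20 and is converted on by the excess base, so both channels end at 21. The same acid treatment then returns to the route at 22. This fallback makes no compound outside the list (F0).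

Step 4. Poor facial discrimination or slow hydride delivery is the main risk, because the 5-benzyloxy group crowds C4 and pushes its substituent out of the ring plane; further reduction of the aryl lactone toward the lactol is a second possibility. Fallback: give up catalyst control. Starting from 7, an achiral copper hydride (Cu(OAc)2·H2O, 1,2-bis(diphenylphosphino)benzene, (EtO)2MeSiH, t-BuOH) gives the racemic lactone F1. Preparative chromatography on a chiral stationary phase separates the enantiomers, the (4S)-lactone F2 is set aside, and the route is rejoined at 8.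

Step 6. The phenol oxygen is six atoms from the carbonyl carbon, so capture of the oxocarbenium ion by the phenol (cyclic mixed ketal, then dehydration to a 4H-chromene) may compete with dioxolane formation. Fallback: mask the phenol before the ketone exists. Starting from 8, the amide 10 is isolated and allylated (allyl bromide, K2CO3, DMF) to the allyl ether amide F3. Addition of 9 gives the allyl ether ketone F4, ketalisation as in step 6 gives the allyl ether ketal F5, and Pd(PPh3)4 (zerovalent palladium) with morpholine removes the allyl group to rejoin at 12. This costs three extra steps.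

Step 9. The two ortho substituents twist the carbinol out of conjugation, so oxidation on the MnO2 surface may be slow. Meanwhile the electron-rich benzylic alcohol can ionise toward a quinone methide and oligomerise, or the free phenol can be oxidised. Fallback: remove the free phenol from the oxidation. Starting from 15, allylation gives the allyl ether aldehyde F6, addition of (benzyloxymethyl)lithium gives the allyl ether carbinol F7, and Dess–Martin periodinane with NaHCO3 gives the allyl ether ketone F8. Deallylation with Pd(PPh3)4 and morpholine rejoins the route at 18.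

Step 12. Incomplete cleavage of the 5-O- and 7-O-benzyl ethers next to the C8 chain is the most likely problem; forcing the reaction risks saturation of the C2=C3 bond or reduction of the chain ketone. Fallback: non-reductive debenzylation of 22 with BCl3 and pentamethylbenzene (CH2Cl2, −78 °C), which leaves the aryl methyl ether and the ketone and arrives directly at 23. This fallback makes no compound outside the list (F0).

## Further compounds

F0 | step 11 | none | none
F1 | step 4 | racemic 5,7-bis(benzyloxy)-4-{2-[4-(benzyloxy)-3-methoxyphenyl]ethyl}-3,4-dihydro-2H-chromen-2-one | COc1cc(CCC2CC(=O)Oc3cc(OCc4ccccc4)cc(OCc4ccccc4)c32)ccc1OCc1ccccc1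
F2 | step 4 | (4S)-5,7-bis(benzyloxy)-4-{2-[4-(benzyloxy)-3-methoxyphenyl]ethyl}-3,4-dihydro-2H-chromen-2-one | COc1cc(CC[C@H]2CC(=O)Oc3cc(OCc4ccccc4)cc(OCc4ccccc4)c32)ccc1OCc1ccccc1
F3 | step 6 | (3R)-3-[2,4-bis(benzyloxy)-6-(prop-2-en-1-yloxy)phenyl]-5-[4-(benzyloxy)-3-methoxyphenyl]-N-methoxy-N-methylpentanamide | COc1cc(CC[C@H](CC(=O)N(C)OC)c2c(OCC=C)cc(OCc3ccccc3)cc2OCc2ccccc2)ccc1OCc1ccccc1
F4 | step 6 | (5R)-5-[2,4-bis(benzyloxy)-6-(prop-2-en-1-yloxy)phenyl]-7-[4-(benzyloxy)-3-methoxyphenyl]-1-phenylheptan-3-one | COc1cc(CC[C@H](CC(=O)CCc2ccccc2)c2c(OCC=C)cc(OCc3ccccc3)cc2OCc2ccccc2)ccc1OCc1ccccc1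
F5 | step 6 | 1,5-bis(benzyloxy)-3-(prop-2-en-1-yloxy)-2-[ketal chain]benzene | COc1cc(CC[C@H](CC2(CCc3ccccc3)OCCO2)c2c(OCc3ccccc3)cc(OCc3ccccc3)cc2OCC=C)ccc1OCc1ccccc1
F6 | step 9 | 4,6-bis(benzyloxy)-2-(prop-2-en-1-yloxy)-3-[ketal chain]benzaldehyde | COc1cc(CC[C@H](CC2(CCc3ccccc3)OCCO2)c2c(OCc3ccccc3)cc(OCc3ccccc3)c(C=O)c2OCC=C)ccc1OCc1ccccc1
F7 | step 9 | 2-(benzyloxy)-1-{4,6-bis(benzyloxy)-2-(prop-2-en-1-yloxy)-3-[ketal chain]phenyl}ethan-1-ol | COc1cc(CC[C@H](CC2(CCc3ccccc3)OCCO2)c2c(OCc3ccccc3)cc(OCc3ccccc3)c(C(O)COCc3ccccc3)c2OCC=C)ccc1OCc1ccccc1
F8 | step 9 | 2-(benzyloxy)-1-{4,6-bis(benzyloxy)-2-(prop-2-en-1-yloxy)-3-[ketal chain]phenyl}ethan-1-one | COc1cc(CC[C@H](CC2(CCc3ccccc3)OCCO2)c2c(OCc3ccccc3)cc(OCc3ccccc3)c(C(=O)COCc3ccccc3)c2OCC=C)ccc1OCc1ccccc1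
F0 | step 12 | none | none
A1 | alternative 1 | {[(3R)-5-[4-(benzyloxy)-3-methoxyphenyl]-3-{[2-(2-phenylethyl)-1,3-dioxolan-2-yl]methyl}pent-1-yn-1-yl]oxy}tri(propan-2-yl)silane | COc1cc(CC[C@H](CC2(CCc3ccccc3)OCCO2)C#CO[Si](C(C)C)(C(C)C)C(C)C)ccc1OCc1ccccc1
A2 | alternative 1 | 3-ethoxycyclobut-2-en-1-one | CCOC1=CC(=O)C1
A3 | alternative 1 | 5-ethoxy-2-[ketal chain]-3-{[tri(propan-2-yl)silyl]oxy}phenol | COc1cc(CC[C@H](CC2(CCc3ccccc3)OCCO2)c2c(O)cc(OCC)cc2O[Si](C(C)C)(C(C)C)C(C)C)ccc1OCc1ccccc1
A4 | alternative 2 | 5-(benzyloxy)-4-iodo-2-[ketal chain]benzene-1,3-diol | COc1cc(CC[C@H](CC2(CCc3ccccc3)OCCO2)c2c(O)cc(OCc3ccccc3)c(I)c2O)ccc1OCc1ccccc1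
A5 | alternative 2 | phenylacetylene, ethynylbenzene | C#Cc1ccccc1
A6 | alternative 2 | carbon monoxide | [C-]#[O+]
A7 | alternative 2 | 5-(benzyloxy)-7-hydroxy-8-[ketal chain]-2-phenyl-4H-chromen-4-one | COc1cc(CC[C@H](CC2(CCc3ccccc3)OCCO2)c2c(O)cc(OCc3ccccc3)c3c(=O)cc(-c4ccccc4)oc23)ccc1OCc1ccccc1
A8 | alternative 3 | methyl 2-[ketal chain]-3,5,7-trioxooctanoate (C2 epimers) | COc1cc(CC[C@H](CC2(CCc3ccccc3)OCCO2)C(C(=O)OC)C(=O)CC(=O)CC(C)=O)ccc1OCc1ccccc1
A9 | alternative 3 | 1-{2,4,6-trihydroxy-3-[ketal chain]phenyl}ethan-1-one | COc1cc(CC[C@H](CC2(CCc3ccccc3)OCCO2)c2c(O)cc(O)c(C(C)=O)c2O)ccc1OCc1ccccc1
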